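**Plan**

- Germacrane numbering: ring C1–C10, lactone O on C6, ring fusion C7, angelate O on C8, tertiary carbinol C10, methylene C11=C13, carbonyl C12. The enabling feature is C3, a bis-allylic carbinol held in the ten-membered ring between C1=C2 (E) and C4(Me)=C5 (Z). It is a reduced divinyl ketone, so its carbon can be supplied as CO between two alkenyl ends.
- Cuts, in retrosynthetic order: C3 carbinol back to the ketone; C2–C3 and C3–C4 together (CO, a C2 alkenylstannane, a C4 alkenyl iodide); O8–acyl; C6–C7 together with O6–C12; C11–C13; C7–C8.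
- Forward: alkynylation joins C7–C8, borylmethylation adds C13, allylboration of (Z)-3-iodobut-2-enal makes C6–C7 and closes the five-membered lactone, and the ten-membered carbocycle closes last when CO enters as C3.
- Stereochemistry: C10 from a Sharpless epoxidation; C8 from a BINOL–titanium-catalysed alkynylation; C6 and C7 together from the chair allylboration (boronate geometry gives anti, hence the trans lactone; C8 chooses the face); C3 from a CBS reduction. 1E comes from syn hydrostannation, 4Z from trans hydroalumination–iodination, and the angelate geometry from angelic acid.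

Key step: step 14

Remark on the chemistry: the β-silyloxy aldehyde and the β-iodo enal of the route are assumed to be used directly after preparation, since neither stores well.

**Route**

Step 1
Reactants: 1 (E)-3-methylpent-2-en-4-yn-1-ol
Product: 2 [(2S,3S)-3-ethynyl-3-methyloxiran-2-yl]methanol
Conditions: Ti(OiPr)4 (10 mol %), L-(+)-diisopropyl tartrate (12 mol %), tBuOOH, 4 Å MS, CH2Cl2, −20 °C
Reagents that add atoms: tert-butyl hydroperoxide, CC(C)(C)OO
Why: Sharpless asymmetric epoxidation: the titanium tartrate complex binds the allylic hydroxyl and, with L-(+)-tartrate, should give the (2S,3S)-epoxide of this geraniol-type E-trisubstituted allylic alcohol, which fixes the future C10, while the electron-poor terminal alkyne is not oxidised.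

Step 2
Reactants: 2 [(2S,3S)-3-ethynyl-3-methyloxiran-2-yl]methanol
Product: 3 (R)-3-methylpent-4-yne-1,3-diol
Conditions: NaAlH2(OCH2CH2OMe)2, THF, −20 → 0 °C; aq. potassium sodium tartrate
Reagents that add atoms: none
Why: Hydroxyl-directed reductive opening of a 2,3-epoxy alcohol: the aluminate bound to O1 delivers hydride intramolecularly to C2 (future C9), so the tertiary C–O bond and its configuration are kept and the 1,3-diol results, and at low temperature this should outrun hydroalumination of the alkyne.

Step 3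
Reactants: 3 (R)-3-methylpent-4-yne-1,3-diol
Product: 4 (R)-3-methyl-1,3-bis(triethylsilyloxy)pent-4-yne
Conditions: Et3SiOTf, 2,6-lutidine, CH2Cl2, −78 → 0 °C
Reagents that add atoms: triethylsilyl trifluoromethanesulfonate, CC[Si](CC)(CC)OS(=O)(=O)C(F)(F)F
Why: Silylation with a silyl triflate and a hindered base, which is reactive enough to cap the tertiary propargylic hydroxyl as well as the primary one.

Step 4
Reactants: 4 (R)-3-methyl-1,3-bis(triethylsilyloxy)pent-4-yne
Product: 5 (R,E)-tributyl[3-methyl-3,5-bis(triethylsilyloxy)pent-1-en-1-yl]stannane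
Conditions: Bu3SnH, PdCl2(PPh3)2 (2 mol %), THF, 0 °C → rt
Reagents that add atoms: tributyltin hydride, CCCC[SnH](CCCC)CCCC
Why: Palladium-catalysed hydrostannation of a terminal alkyne is a syn addition, and the fully substituted silyloxy-bearing propargylic carbon sends tin to the terminal carbon, so the E-alkenylstannane (future C1=C2) should form.

Step 5
Reactants: 5 (R,E)-tributyl[3-methyl-3,5-bis(triethylsilyloxy)pent-1-en-1-yl]stannane
Product: 7 (R,E)-3-methyl-3-(triethylsilyloxy)-5-(tributylstannyl)pent-4-enal, via alkoxysulfonium chloride 6 (not isolated)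
Conditions: (COCl)2, DMSO, CH2Cl2, −78 → −40 °C; then Et3N, −78 °C → rt
Reagents that add atoms: none
Why: Swern oxidation applied directly to a primary triethylsilyl ether: chlorodimethylsulfonium chloride attacks the unhindered primary silyl ether oxygen, Et3SiCl leaves and the alkoxysulfonium salt collapses to the aldehyde on addition of base, whereas the tertiary silyl ether is too hindered to react and the stannane sees no free acid.

Step 6
Reactants: 7 (R,E)-3-methyl-3-(triethylsilyloxy)-5-(tributylstannyl)pent-4-enal; 8 methyl propiolate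
Product: 10 methyl (4R,6R,7E)-4-hydroxy-6-methyl-6-(triethylsilyloxy)-8-(tributylstannyl)oct-7-en-2-ynoate, via alkynylzinc 9 (not isolated)
Conditions: 8, Et2Zn, HMPA, CH2Cl2, rt; (S)-BINOL (40 mol %), Ti(OiPr)4 (1 equiv); then 7, rt; aq. NH4Cl
Reagents that add atoms: none
Why: Catalytic asymmetric alkynylation of an aldehyde (alkynylzinc addition under a BINOL–titanium catalyst): the complex of (S)-BINOL should deliver the alkynyl group to the Si face of the aldehyde, which gives the (R)-carbinol that becomes C8, the distant C10 centre having little say.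

Step 7
Reactants: 10 methyl (4R,6R,7E)-4-hydroxy-6-methyl-6-(triethylsilyloxy)-8-(tributylstannyl)oct-7-en-2-ynoate
Product: 11 methyl (4R,6R,7E)-6-methyl-4,6-bis(triethylsilyloxy)-8-(tributylstannyl)oct-7-en-2-ynoate
Conditions: Et3SiCl, imidazole, CH2Cl2, 0 °C
Reagents that add atoms: chlorotriethylsilane, CC[Si](CC)(CC)Cl
Why: Silylation of the secondary propargylic alcohol under mild base, which leaves the ynoate and the stannane alone.

Step 8
Reactants: 11 methyl (4R,6R,7E)-6-methyl-4,6-bis(triethylsilyloxy)-8-(tributylstannyl)oct-7-en-2-ynoate; 12 2-(iodomethyl)-4,4,5,5-tetramethyl-1,3,2-dioxaborolane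
Product: 14 methyl (2Z,4R,6R,7E)-6-methyl-2-[(4,4,5,5-tetramethyl-1,3,2-dioxaborolan-2-yl)methyl]-4,6-bis(triethylsilyloxy)-8-(tributylstannyl)octa-2,7-dienoate, via alkenylalane 13 (not isolated)
Conditions: iBu2AlH, HMPA, THF, 0 °C; then 12, 0 °C → rt
Reagents that add atoms: none
Why: Conjugate syn hydroalumination of the ynoate by the iBu2AlH–HMPA complex places Al on C11 and H on C7 on the same side, and the alkenylalane then adds to boron of 12 and the resulting borate undergoes 1,2-migration with loss of iodide (Matteson-type homologation) with retention at the alkenyl carbon, so C8 ends up cis to the ester and trans to CH2B.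

Step 9
Reactants: 15 but-2-yn-1-ol
Product: 17 (Z)-3-iodobut-2-en-1-ol, via cyclic alkenylalanate 16 (not isolated)
Conditions: NaAlH2(OCH2CH2OMe)2, THF, 0 °C → rt; then I2, −78 → 0 °C
Reagents that add atoms: iodine, [I][I]
Why: Trans hydroalumination of a propargylic alcohol: the alkoxide-bound aluminate delivers hydride to C2 and closes a five-membered alkenylalanate with Al on C3 cis to CH2O, and iodinolysis of the C–Al bond with retention gives the Z-iodide.

Step 10
Reactants: 17 (Z)-3-iodobut-2-en-1-ol
Product: 18 (Z)-3-iodobut-2-enal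
Conditions: MnO2, CH2Cl2, rt, dark
Reagents that add atoms: none
Why: Allylic alcohol oxidation with MnO2 under neutral conditions, which should leave the Z geometry and the C–I bond intact.

Step 11
Reactants: 14 methyl (2Z,4R,6R,7E)-6-methyl-2-[(4,4,5,5-tetramethyl-1,3,2-dioxaborolan-2-yl)methyl]-4,6-bis(triethylsilyloxy)-8-(tributylstannyl)octa-2,7-dienoate; 18 (Z)-3-iodobut-2-enal
Product: 20 (4S,5S)-5-[(Z)-2-iodoprop-1-en-1-yl]-3-methylidene-4-[(1R,3R,4E)-3-methyl-1,3-bis(triethylsilyloxy)-5-(tributylstannyl)pent-4-en-1-yl]oxolan-2-one, via borate ester 19 (not isolated)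
Conditions: Sc(OTf)3 (10 mol %), 4 Å MS, toluene, 0 °C → rt
Reagents that add atoms: none
Why: Lewis-acid-catalysed allylboration through a closed six-membered chair followed by lactonisation of the borate onto the neighbouring ester: C8 lies trans to CH2B and is therefore equatorial, the aldehyde substituent is equatorial too, so the anti adduct and hence the trans lactone result (C6 and C7), and with H8 eclipsing C7=C11 to avoid allylic strain with the cis ester the aldehyde should approach C7 anti to the C9 chain, which gives the configuration drawn; no protic acid is used so that the stannane survives.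

Step 12
Reactants: 20 (4S,5S)-5-[(Z)-2-iodoprop-1-en-1-yl]-3-methylidene-4-[(1R,3R,4E)-3-methyl-1,3-bis(triethylsilyloxy)-5-(tributylstannyl)pent-4-en-1-yl]oxolan-2-one
Product: 21 (4R,5S)-4-[(1R,3R,4E)-1,3-dihydroxy-3-methyl-5-(tributylstannyl)pent-4-en-1-yl]-5-[(Z)-2-iodoprop-1-en-1-yl]-3-methylideneoxolan-2-one
Conditions: HF·pyridine, pyridine, THF, 0 °C → rt
Reagents that add atoms: none
Why: Fluoride-mediated desilylation: pyridine-buffered HF·pyridine cleaves the secondary and the tertiary triethylsilyl ether without protodestannylation, opening of the lactone or ionisation of the allylic C6–O bond.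

Step 13
Reactants: 21 (4R,5S)-4-[(1R,3R,4E)-1,3-dihydroxy-3-methyl-5-(tributylstannyl)pent-4-en-1-yl]-5-[(Z)-2-iodoprop-1-en-1-yl]-3-methylideneoxolan-2-one; 22 angelic acid
Product: 24 (1R,3R,4E)-3-hydroxy-1-[(2S,3R)-2-[(Z)-2-iodoprop-1-en-1-yl]-4-methylidene-5-oxooxolan-3-yl]-3-methyl-5-(tributylstannyl)pent-4-en-1-yl (Z)-2-methylbut-2-enoate, via mixed anhydride 23 (not isolated)
Conditions: 22, 2,4,6-Cl3C6H2COCl, Et3N, toluene, rt; then 21, toluene, 60 °C
Reagents that add atoms: none
Why: Yamaguchi-type mixed-anhydride esterification: the preformed angelic 2,4,6-trichlorobenzoic anhydride acylates only the secondary C8 hydroxyl (the tertiary C10 hydroxyl is inert), leaving out nucleophilic catalysts should keep the Z geometry of the angelate, and the diol is acylated directly after step 12 so that the lactone has no time to migrate to O8.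

Step 14
Reactants: 24 (1R,3R,4E)-3-hydroxy-1-[(2S,3R)-2-[(Z)-2-iodoprop-1-en-1-yl]-4-methylidene-5-oxooxolan-3-yl]-3-methyl-5-(tributylstannyl)pent-4-en-1-yl (Z)-2-methylbut-2-enoate; 25 carbon monoxide
Product: 26 (1E,4Z,6R,7R,8R,10R)-8-angeloyloxy-10-hydroxy-3-oxogermacra-1,4,11(13)-trien-12,6-olide
Conditions: Pd2(dba)3 (10 mol %), AsPh3 (40 mol %), CO (3 atm), DMF, 45 °C; 24 added by syringe pump, final 1 mM
Reagents that add atoms: none
Why: Oxidative addition of zerovalent palladium to the alkenyl iodide at C4 is followed by uptake of CO, which turns the alkenylpalladium into an acyl complex of divalent palladium whose carbonyl carbon is the future C3; transfer of the C2 alkenyl group from tin to palladium and C–C reductive elimination then complete the ketone, so that C3–C4 and C2–C3 are both made around the carbon of CO. The closest known reaction type is the carbonylative Stille macrocyclisation of an alkenyl halide or triflate with an alkenylstannane to a macrocyclic cross-conjugated dienone, and ten ring atoms is the lower limit of what that chemistry has delivered. The ten-membered carbocycle closes in the reductive elimination from an eleven-membered acyl(alkenyl)palladacycle and is thereby fused onto the trans lactone that is already in place. No stereocentre is formed, and the 1E and 4Z geometries are carried over unchanged from the stannane and the iodide. The step needs CO uptake and ring closure to win over coupling without CO, Heck-type insertion of C11=C13 and chain growth: coupling without CO would have to build a nine-membered ring holding an E and a Z alkene and the Heck path a bridged bicycle, both more strained than the ten-membered dienone, while the trans lactone and the Z alkene already turn C4 towards the arm that carries C2. The hindered trisubstituted end is the iodide and the fast-transmetalating unhindered end the stannane, the E alkene keeps the free C10 hydroxyl away from the acyl centre, and CO pressure with slow addition at high dilution suppresses the remaining side paths.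

Step 15
Reactants: 26 (1E,4Z,6R,7R,8R,10R)-8-angeloyloxy-10-hydroxy-3-oxogermacra-1,4,11(13)-trien-12,6-olide
Product: 27 (1E,3R,4Z,6R,7R,8R,10R)-8-angeloyloxy-3,10-dihydroxygermacra-1,4,11(13)-trien-12,6-olide (CNP0262559.4)
Conditions: (S)-2-methyl-CBS-oxazaborolidine (50 mol %), catecholborane, toluene, −78 °C; pH 7 buffer
Reagents that add atoms: none
Why: Corey–Bakshi–Shibata reduction: in the complex of the ketone with the (S)-oxazaborolidine the α-methyl-branched C4 alkenyl arm should act as the large group and the C2 arm as the small one, so hydride is delivered to the face that gives the (3R)-carbinol, and catecholborane at −78 °C reduces only the ketone in 1,2-fashion, not the methylene lactone or the angelate.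

**Compound list**

1 | (E)-3-methylpent-2-en-4-yn-1-ol | C#C/C(C)=C/CO | starting material
2 | [(2S,3S)-3-ethynyl-3-methyloxiran-2-yl]methanol | C#C[C@]1(C)O[C@H]1CO | intermediate
3 | (R)-3-methylpent-4-yne-1,3-diol | C#C[C@](C)(O)CCO | intermediate
4 | (R)-3-methyl-1,3-bis(triethylsilyloxy)pent-4-yne | C#C[C@](C)(O[Si](CC)(CC)CC)CCO[Si](CC)(CC)CC | intermediate
5 | (R,E)-tributyl[3-methyl-3,5-bis(triethylsilyloxy)pent-1-en-1-yl]stannane | CCCC[Sn](CCCC)(CCCC)/C=C/[C@](C)(O[Si](CC)(CC)CC)CCO[Si](CC)(CC)CC | intermediate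
6 | alkoxydimethylsulfonium chloride of the primary oxygen of 5 (tertiary silyl ether, R centre and E-stannane unchanged) | CCCC[Sn](CCCC)(CCCC)/C=C/[C@](C)(O[Si](CC)(CC)CC)CCO[S+](C)C.[Cl-] | intermediate
7 | (R,E)-3-methyl-3-(triethylsilyloxy)-5-(tributylstannyl)pent-4-enal | CCCC[Sn](CCCC)(CCCC)/C=C/[C@](C)(O[Si](CC)(CC)CC)CC=O | intermediate
8 | methyl propiolate | C#CC(=O)OC | starting material
9 | methyl 3-(ethylzincio)prop-2-ynoate | CC[Zn]C#CC(=O)OC | intermediate
10 | methyl (4R,6R,7E)-4-hydroxy-6-methyl-6-(triethylsilyloxy)-8-(tributylstannyl)oct-7-en-2-ynoate | CCCC[Sn](CCCC)(CCCC)/C=C/[C@](C)(O[Si](CC)(CC)CC)C[C@@H](O)C#CC(=O)OC | intermediate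
11 | methyl (4R,6R,7E)-6-methyl-4,6-bis(triethylsilyloxy)-8-(tributylstannyl)oct-7-en-2-ynoate | CCCC[Sn](CCCC)(CCCC)/C=C/[C@](C)(O[Si](CC)(CC)CC)C[C@@H](O[Si](CC)(CC)CC)C#CC(=O)OC | intermediate
12 | 2-(iodomethyl)-4,4,5,5-tetramethyl-1,3,2-dioxaborolane | ICB1OC(C)(C)C(C)(C)O1 | starting material
13 | methyl (2E,4R,6R,7E)-2-(diisobutylalumanyl)-6-methyl-4,6-bis(triethylsilyloxy)-8-(tributylstannyl)octa-2,7-dienoate (H and Al cis) | CCCC[Sn](CCCC)(CCCC)/C=C/[C@](C)(O[Si](CC)(CC)CC)C[C@@H](O[Si](CC)(CC)CC)/C=C(/[Al](CC(C)C)CC(C)C)C(=O)OC | intermediate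
14 | methyl (2Z,4R,6R,7E)-6-methyl-2-[(4,4,5,5-tetramethyl-1,3,2-dioxaborolan-2-yl)methyl]-4,6-bis(triethylsilyloxy)-8-(tributylstannyl)octa-2,7-dienoate | CCCC[Sn](CCCC)(CCCC)/C=C/[C@](C)(O[Si](CC)(CC)CC)C[C@@H](O[Si](CC)(CC)CC)/C=C(/CB1OC(C)(C)C(C)(C)O1)C(=O)OC | intermediate
15 | but-2-yn-1-ol | CC#CCO | starting material
16 | sodium 2,2-bis(2-methoxyethoxy)-3-methyl-2,5-dihydro-1,2-oxaaluminol-2-uide (five-membered alkenylalanate, Al on C3 cis to CH2O) | CC1=CCO[Al-]1(OCCOC)OCCOC.[Na+] | intermediate
17 | (Z)-3-iodobut-2-en-1-ol | OC/C=C(/C)I | intermediate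
18 | (Z)-3-iodobut-2-enal | O=C/C=C(/C)I | intermediate
19 | pinacol borate of the open anti adduct: methyl 2-methylidene ester whose C7 carries the C6 carbinol (as O–B(pin), with the (Z)-2-iodoprop-1-enyl group) and the bis-silylated stannyl arm; C6, C7, C8, C10 as in 20 | COC(=O)C(=C)[C@@H]([C@H](OB1OC(C)(C)C(C)(C)O1)/C=C(/C)I)[C@H](O[Si](CC)(CC)CC)C[C@@](C)(O[Si](CC)(CC)CC)/C=C/[Sn](CCCC)(CCCC)CCCC | intermediate
20 | (4S,5S)-5-[(Z)-2-iodoprop-1-en-1-yl]-3-methylidene-4-[(1R,3R,4E)-3-methyl-1,3-bis(triethylsilyloxy)-5-(tributylstannyl)pent-4-en-1-yl]oxolan-2-one (trans lactone) | C=C1C(=O)O[C@H](/C=C(/C)I)[C@H]1[C@H](O[Si](CC)(CC)CC)C[C@@](C)(O[Si](CC)(CC)CC)/C=C/[Sn](CCCC)(CCCC)CCCC | intermediate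
21 | (4R,5S)-4-[(1R,3R,4E)-1,3-dihydroxy-3-methyl-5-(tributylstannyl)pent-4-en-1-yl]-5-[(Z)-2-iodoprop-1-en-1-yl]-3-methylideneoxolan-2-one | C=C1C(=O)O[C@H](/C=C(/C)I)[C@H]1[C@H](O)C[C@@](C)(O)/C=C/[Sn](CCCC)(CCCC)CCCC | intermediate
22 | angelic acid, (Z)-2-methylbut-2-enoic acid | C/C=C(/C)C(=O)O | starting material
23 | (Z)-2-methylbut-2-enoic 2,4,6-trichlorobenzoic anhydride | C/C=C(/C)C(=O)OC(=O)c1c(Cl)cc(Cl)cc1Cl | intermediate
24 | (1R,3R,4E)-3-hydroxy-1-[(2S,3R)-2-[(Z)-2-iodoprop-1-en-1-yl]-4-methylidene-5-oxooxolan-3-yl]-3-methyl-5-(tributylstannyl)pent-4-en-1-yl (Z)-2-methylbut-2-enoate | C=C1C(=O)O[C@H](/C=C(/C)I)[C@H]1[C@H](OC(=O)/C(C)=C\C)C[C@@](C)(O)/C=C/[Sn](CCCC)(CCCC)CCCC | intermediate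
25 | carbon monoxide | [C-]#[O+] | starting material
26 | (1E,4Z,6R,7R,8R,10R)-8-angeloyloxy-10-hydroxy-3-oxogermacra-1,4,11(13)-trien-12,6-olide | C=C1C(=O)O[C@@H]2/C=C(/C)C(=O)/C=C/[C@](C)(O)C[C@@H](OC(=O)/C(C)=C\C)[C@@H]12 | intermediate
27 | (1E,3R,4Z,6R,7R,8R,10R)-8-angeloyloxy-3,10-dihydroxygermacra-1,4,11(13)-trien-12,6-olide | C=C1C(=O)O[C@@H]2/C=C(/C)[C@H](O)/C=C/[C@](C)(O)C[C@@H](OC(=O)/C(C)=C\C)[C@@H]12 | target

**Count**

Total step count: 15. Longest linear sequence: 13 steps (steps 1–8 and 11–15, from 1 to 27); steps 9 and 10 form the side branch to 18.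

**Steps most likely to fail**

Step 14. The ring has only ten members, so closure may be too slow. The acylpalladium can then be captured by the C11=C13 methylene in a Heck-type insertion, or ends of different molecules can couple into chains. The fallback sets out from 24 and comes back at 26 by masking the methylene before the closure. Conjugate addition of dimethylamine (Me2NH, THF, 0 °C) to 24 should give the 13-dimethylamino-11,13-dihydro seco compound F1, in which C11 is sp3 and no Heck acceptor is left. The carbonylative closure under the conditions of step 14 should then give the amino dienone F2. Methylation with MeI gives the trimethylammonium iodide F3, and aqueous NaHCO3 eliminates trimethylamine and restores the methylene lactone 26.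

Step 11. The C8 centre may steer the aldehyde to the other face of C7 than the allylic-strain model predicts, which would give the trans lactone epimeric at both C6 and C7. Loss of tin under the Lewis acid is the second concern. The fallback sets out from 7 and comes back at 24 by running the sequence in the C8-epimeric series and inverting C8 at the acylation. Step 6 with (R)-BINOL gives the (8S)-hydroxy ynoate F4, and silylation gives its bis-silyl ether F5. Hydroalumination gives the (8S)-alkenylalane F6 (not isolated), which is alkylated with 12 to the (8S)-allylboronate F7. Allylboration of 18 through the (8S)-borate ester F8 (not isolated) should now give the (8S)-lactone F9 with C6 and C7 as in 20, and HF·pyridine gives the (8S)-diol F10. A Mitsunobu esterification of F10 with angelic acid 22 (PPh3, DIAD, toluene, 0 °C) inverts C8 while installing the angelate, which is 24.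

Step 15. Facial selectivity may be poor, because both arms of the ketone are ring alkenes that the catalyst may not tell apart well, and the ring conformation may oppose the catalyst. The fallback sets out from 26 and comes back at 27 by substrate control with recycling. Luche reduction (NaBH4, CeCl3·7H2O, MeOH, −78 °C) gives clean 1,2-reduction from the outer face of the preferred ring conformer. The (3S)-epimer F11 that accompanies 27 is separated, oxidised back to 26 with MnO2 and sent through the reduction again.

**Further compounds**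

F1 | step 14 | dimethylamine adduct of 24 (13-dimethylamino-11,13-dihydro, CH2NMe2 on C11 trans to C8) | CN(C)C[C@@H]1C(=O)O[C@H](/C=C(/C)I)[C@H]1[C@H](OC(=O)/C(C)=C\C)C[C@@](C)(O)/C=C/[Sn](CCCC)(CCCC)CCCC
F2 | step 14 | dimethylamine adduct of 26 (13-dimethylamino-11,13-dihydro dienone) | CN(C)C[C@@H]1C(=O)O[C@@H]2/C=C(/C)C(=O)/C=C/[C@](C)(O)C[C@@H](OC(=O)/C(C)=C\C)[C@@H]12
F3 | step 14 | trimethylammonium iodide of F2 | C[N+](C)(C)C[C@@H]1C(=O)O[C@@H]2/C=C(/C)C(=O)/C=C/[C@](C)(O)C[C@@H](OC(=O)/C(C)=C\C)[C@@H]12.[I-]
F4 | step 11 | methyl (4S,6R,7E)-4-hydroxy-6-methyl-6-(triethylsilyloxy)-8-(tributylstannyl)oct-7-en-2-ynoate | CCCC[Sn](CCCC)(CCCC)/C=C/[C@](C)(O[Si](CC)(CC)CC)C[C@H](O)C#CC(=O)OC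
F5 | step 11 | methyl (4S,6R,7E)-6-methyl-4,6-bis(triethylsilyloxy)-8-(tributylstannyl)oct-7-en-2-ynoate | CCCC[Sn](CCCC)(CCCC)/C=C/[C@](C)(O[Si](CC)(CC)CC)C[C@H](O[Si](CC)(CC)CC)C#CC(=O)OC
F6 | step 11 | C8 epimer of alkenylalane 13 | CCCC[Sn](CCCC)(CCCC)/C=C/[C@](C)(O[Si](CC)(CC)CC)C[C@H](O[Si](CC)(CC)CC)/C=C(/[Al](CC(C)C)CC(C)C)C(=O)OC
F7 | step 11 | C8 epimer of allylboronate 14 | CCCC[Sn](CCCC)(CCCC)/C=C/[C@](C)(O[Si](CC)(CC)CC)C[C@H](O[Si](CC)(CC)CC)/C=C(/CB1OC(C)(C)C(C)(C)O1)C(=O)OC
F8 | step 11 | C8 epimer of borate ester 19 | COC(=O)C(=C)[C@@H]([C@H](OB1OC(C)(C)C(C)(C)O1)/C=C(/C)I)[C@@H](O[Si](CC)(CC)CC)C[C@@](C)(O[Si](CC)(CC)CC)/C=C/[Sn](CCCC)(CCCC)CCCC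
F9 | step 11 | C8 epimer of lactone 20 | C=C1C(=O)O[C@H](/C=C(/C)I)[C@H]1[C@@H](O[Si](CC)(CC)CC)C[C@@](C)(O[Si](CC)(CC)CC)/C=C/[Sn](CCCC)(CCCC)CCCC
F10 | step 11 | C8 epimer of diol 21 | C=C1C(=O)O[C@H](/C=C(/C)I)[C@H]1[C@@H](O)C[C@@](C)(O)/C=C/[Sn](CCCC)(CCCC)CCCC
F11 | step 15 | C3 epimer of 27, (3S)-carbinol | C=C1C(=O)O[C@@H]2/C=C(/C)[C@@H](O)/C=C/[C@](C)(O)C[C@@H](OC(=O)/C(C)=C\C)[C@@H]12
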